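Retrosynthesis: the ethyl and benzyl O–C bonds are cut last; ring C is opened at O1–C2 (cyclodehydration) and at C2–C3 (aroylation of a ketone enolate with the intact ring B acid chloride); the two-carbon unit is removed at C4–C4a (aryllithium plus Weinreb amide).
Ring A carries oxygen on C5, C7 and C8a, alternating with C4a, C6 and the prenylated C8; this is the pattern of a vinylketene joined to an ynol ether, so ring A is cut at C7–C8, C4a–C8a and C6–C7 into 3-ethoxycyclobut-2-en-1-one and a prenyl-bearing siloxyalkyne.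
The siloxyalkyne goes back to prenyl bromide and ethynylmagnesium bromide (bond between the prenyl CH2 and the alkyne).
Forward: alkyne chain (steps 1–2), ring A by benzannulation (step 3), desilylation, bis-acetal protection and acylation at C4a (steps 4–6), ring B joined at C2–C3 (steps 7–8), ring C closed last (step 9), ethers cleaved (step 10).
Stereochemistry: the target has no stereocentre and no configured double bond; the centres that appear on the way are racemic and vanish on aromatisation.

Key step: step 3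

Remark on the chemistry: desilylation in step 4 gives a resorcinol with two equivalent hydroxyls, so taking the silyloxy carbon of the benzannulation product as C8a and the hydroxyl carbon as C7 is a labelling choice that the later steps cannot contradict; 3-ethoxycyclobut-2-en-1-one, 2-(benzyloxy)-N-methoxy-N-methylacetamide and 3,4-bis(benzyloxy)benzoic acid are taken as purchased.

Step 1
Reactants: 1 prenyl bromide (1-bromo-3-methylbut-2-ene); 2 ethynylmagnesium bromide
Product: 3 5-methylhex-4-en-1-yne
Conditions: CuBr (5 mol %), THF, 0 °C → rt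
Reagents that add atoms: none
Why: Copper-catalysed SN2 allylation of an alkynyl Grignard reagent at the primary carbon of the allylic bromide is the standard entry to skipped 1,4-enynes.

Step 2
Reactants: 3 5-methylhex-4-en-1-yne
Product: 6 triisopropyl(5-methylhex-4-en-1-ynyloxy)silane, via lithium acetylide 4 (not isolated), via lithium ynolate 5 (not isolated)
Conditions: n-BuLi, THF, −78 °C; LiOOtBu (from tBuOOH and LiN(SiMe3)2), −78 → 0 °C; iPr3SiOTf, −78 → 0 °C
Reagents that add atoms: tert-butyl hydroperoxide (used as its lithium salt), CC(C)(C)OO; triisopropylsilyl trifluoromethanesulfonate, CC(C)[Si](C(C)C)(C(C)C)OS(=O)(=O)C(F)(F)F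
Why: Oxidation of a lithium acetylide by the electrophilic oxygen of lithium tert-butyl peroxide gives the ynolate, and O-silylation with the bulky silyl triflate should give the siloxyalkyne and not a silylketene.

Step 3
Reactants: 6 triisopropyl(5-methylhex-4-en-1-ynyloxy)silane; 7 3-ethoxycyclobut-2-en-1-one
Product: 12 5-ethoxy-2-(3-methylbut-2-enyl)-3-(triisopropylsilyloxy)phenol, via vinylketene 8 (not isolated), via vinylcyclobutenone 9 (not isolated), via dienylketene 10 (not isolated), via cyclohexadienone 11 (not isolated)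
Conditions: PhMe, 80 → 110 °C (1.3 equiv of 7)
Reagents that add atoms: none
Why: Heat opens 7 by 4π electrocyclic ring opening to vinylketene 8, whose carbonyl carbon is attacked by the prenyl-bearing, electron-rich carbon of siloxyalkyne 6 in a ketene–alkyne [2+2] cycloaddition that forms C7–C8 and C4a–C8a and gives cyclobutenone 9. A second 4π opening turns 9 into dienylketene 10, which closes ring A by a thermal 6π electrocyclisation (six-membered carbocycle, C6–C7 bond) to dienone 11, and enolisation gives phenol 12. The closest known reaction type is the Danheiser benzannulation of cyclobutenones with siloxyalkynes to resorcinol monosilyl ethers; here the 3-ethoxy group only adds a third, differently masked oxygen. No stereocentre is formed, and the racemic centre of 9 is lost on ring opening. The selectivity needed is the orientation of the [2+2] step, and it is secured by the polarisation of the ynol ether, whose oxygen makes the prenyl-bearing carbon the nucleophile toward the ketene carbonyl carbon. The prenyl carbon should therefore end up between the hydroxyl carbon (C7) and the silyloxy carbon (C8a), with the ethoxy carbon (C5) para to it.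

Step 4
Reactants: 12 5-ethoxy-2-(3-methylbut-2-enyl)-3-(triisopropylsilyloxy)phenol
Product: 13 5-ethoxy-2-(3-methylbut-2-enyl)benzene-1,3-diol
Conditions: Bu4NF, AcOH, THF, 0 °C
Reagents that add atoms: none
Why: Fluoride-mediated desilylation of an aryl silyl ether, buffered with acetic acid so that the electron-rich phenoxide is not exposed to air oxidation, should give the resorcinol.

Step 5
Reactants: 13 5-ethoxy-2-(3-methylbut-2-enyl)benzene-1,3-diol
Product: 14 5-ethoxy-1,3-bis(methoxymethoxy)-2-(3-methylbut-2-enyl)benzene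
Conditions: NaH, MOMCl, DMF, 0 °C → rt
Reagents that add atoms: chloromethyl methyl ether, COCCl
Why: Williamson-type O-alkylation of both sodium phenoxides installs acetals that direct the coming ortho-lithiation and can later be removed by mild acid.

Step 6
Reactants: 14 5-ethoxy-1,3-bis(methoxymethoxy)-2-(3-methylbut-2-enyl)benzene; 15 2-(benzyloxy)-N-methoxy-N-methylacetamide
Product: 18 2-(benzyloxy)-1-[6-ethoxy-2,4-bis(methoxymethoxy)-3-(3-methylbut-2-enyl)phenyl]ethan-1-one, via aryllithium 16 (not isolated), via tetrahedral lithium adduct 17 (not isolated)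
Conditions: n-BuLi, THF, 0 °C; then 15, −78 → 0 °C; aq. NH4Cl
Reagents that add atoms: none
Why: Directed ortho-metalation at a ring C–H flanked by the acetal and ethoxy oxygens (the two ring hydrogens are equivalent) followed by Weinreb ketone synthesis, in which the chelated adduct prevents over-addition, should form the C4–C4a bond.

Step 7
Reactants: 19 3,4-bis(benzyloxy)benzoic acid
Product: 20 3,4-bis(benzyloxy)benzoyl chloride
Conditions: (COCl)2, DMF (cat.), CH2Cl2, 0 °C → rt
Reagents that add atoms: oxalyl chloride, O=C(Cl)C(=O)Cl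
Why: Acid chloride formation with oxalyl chloride under Vilsmeier-type catalysis by DMF is routine and leaves benzyl ethers untouched.

Step 8
Reactants: 18 2-(benzyloxy)-1-[6-ethoxy-2,4-bis(methoxymethoxy)-3-(3-methylbut-2-enyl)phenyl]ethan-1-one; 20 3,4-bis(benzyloxy)benzoyl chloride
Product: 22 2-(benzyloxy)-1-[3,4-bis(benzyloxy)phenyl]-3-[6-ethoxy-2,4-bis(methoxymethoxy)-3-(3-methylbut-2-enyl)phenyl]propane-1,3-dione (racemic), via lithium enolate 21 (not isolated)
Conditions: LiN(SiMe3)2 (2.2 equiv), THF, −78 °C; then 20, −78 → 0 °C; aq. NH4Cl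
Reagents that add atoms: none
Why: Crossed Claisen-type C-acylation of the lithium enolate of an aryl ketone with an aroyl chloride forms the C2–C3 bond, the second equivalent of base taking up the acidic 1,3-diketone as it forms.

Step 9
Reactants: 22 2-(benzyloxy)-1-[3,4-bis(benzyloxy)phenyl]-3-[6-ethoxy-2,4-bis(methoxymethoxy)-3-(3-methylbut-2-enyl)phenyl]propane-1,3-dione
Product: 25 3-(benzyloxy)-2-[3,4-bis(benzyloxy)phenyl]-5-ethoxy-7-hydroxy-8-(3-methylbut-2-enyl)-4H-chromen-4-one, via dihydroxy diketone 23 (not isolated), via cyclic hemiketal 24 (not isolated)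
Conditions: 3 M aq. HCl, MeOH/THF, 50 °C
Reagents that add atoms: none
Why: Acidic methanolysis of the two acetals frees the C8a hydroxyl, which adds to the ring B ketone and loses water (the cyclodehydration that ends Baker–Venkataraman-type flavone syntheses), while the ethyl ether on C5 blocks closure through the other ortho oxygen so that only the 8-prenyl isomer can form.

Step 10
Reactants: 25 3-(benzyloxy)-2-[3,4-bis(benzyloxy)phenyl]-5-ethoxy-7-hydroxy-8-(3-methylbut-2-enyl)-4H-chromen-4-one
Product: 26 8-prenylquercetin, 2-(3,4-dihydroxyphenyl)-3,5,7-trihydroxy-8-(3-methylbut-2-enyl)-4H-chromen-4-one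
Conditions: BCl3, C6HMe5, 2,6-di-tert-butylpyridine, CH2Cl2, −78 °C → rt; then MeOH, H2O
Reagents that add atoms: none
Why: Lewis-acid ether cleavage in which BCl3 passes the three benzyl groups to pentamethylbenzene (Friedel–Crafts trap) and cleaves the 5-ethyl ether through its chelate with the C4 carbonyl by chloride SN2 attack, while the hindered pyridine, which cannot bind boron, takes up HCl so that the prenyl double bond should stay unprotonated.

Compound list
1 | prenyl bromide (1-bromo-3-methylbut-2-ene) | CC(C)=CCBr | starting material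
2 | ethynylmagnesium bromide | C#C[Mg]Br | starting material
3 | 5-methylhex-4-en-1-yne | CC(C)=CCC#C | intermediate
4 | (5-methylhex-4-en-1-ynyl)lithium (lithium acetylide) | [Li]C#CCC=C(C)C | intermediate
5 | lithium 5-methylhex-4-en-1-yn-1-olate (lithium ynolate) | [Li]OC#CCC=C(C)C | intermediate
6 | triisopropyl(5-methylhex-4-en-1-ynyloxy)silane | CC(C)=CCC#CO[Si](C(C)C)(C(C)C)C(C)C | intermediate
7 | 3-ethoxycyclobut-2-en-1-one | CCOC1=CC(=O)C1 | starting material
8 | 3-ethoxybuta-1,3-dien-1-one (vinylketene) | C=C(OCC)C=C=O | intermediate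
9 | 4-(1-ethoxyethenyl)-2-(3-methylbut-2-enyl)-3-(triisopropylsilyloxy)cyclobut-2-en-1-one (racemic) | CCOC(=C)C1C(=O)C(CC=C(C)C)=C1O[Si](C(C)C)(C(C)C)C(C)C | intermediate
10 | (3E)-5-ethoxy-2-(3-methylbut-2-enyl)-3-(triisopropylsilyloxy)hexa-1,3,5-trien-1-one (dienylketene) | O=C=C(CC=C(C)C)/C(O[Si](C(C)C)(C(C)C)C(C)C)=C\C(OCC)=C | intermediate
11 | 5-ethoxy-2-(3-methylbut-2-enyl)-3-(triisopropylsilyloxy)cyclohexa-2,4-dien-1-one | CCOC1=CC(O[Si](C(C)C)(C(C)C)C(C)C)=C(CC=C(C)C)C(=O)C1 | intermediate
12 | 5-ethoxy-2-(3-methylbut-2-enyl)-3-(triisopropylsilyloxy)phenol | CC(C)=CCc1c(O)cc(OCC)cc1O[Si](C(C)C)(C(C)C)C(C)C | intermediate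
13 | 5-ethoxy-2-(3-methylbut-2-enyl)benzene-1,3-diol | CCOc1cc(O)c(CC=C(C)C)c(O)c1 | intermediate
14 | 5-ethoxy-1,3-bis(methoxymethoxy)-2-(3-methylbut-2-enyl)benzene | CCOc1cc(OCOC)c(CC=C(C)C)c(OCOC)c1 | intermediate
15 | 2-(benzyloxy)-N-methoxy-N-methylacetamide | CON(C)C(=O)COCc1ccccc1 | starting material
16 | [6-ethoxy-2,4-bis(methoxymethoxy)-3-(3-methylbut-2-enyl)phenyl]lithium | [Li]c1c(OCC)cc(OCOC)c(CC=C(C)C)c1OCOC | intermediate
17 | lithium 2-(benzyloxy)-1-[6-ethoxy-2,4-bis(methoxymethoxy)-3-(3-methylbut-2-enyl)phenyl]-1-[methoxy(methyl)amino]ethan-1-olate (racemic) | [Li]OC(COCc1ccccc1)(N(C)OC)c1c(OCC)cc(OCOC)c(CC=C(C)C)c1OCOC | intermediate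
18 | 2-(benzyloxy)-1-[6-ethoxy-2,4-bis(methoxymethoxy)-3-(3-methylbut-2-enyl)phenyl]ethan-1-one | CCOc1cc(OCOC)c(CC=C(C)C)c(OCOC)c1C(=O)COCc1ccccc1 | intermediate
19 | 3,4-bis(benzyloxy)benzoic acid | O=C(O)c1ccc(OCc2ccccc2)c(OCc2ccccc2)c1 | starting material
20 | 3,4-bis(benzyloxy)benzoyl chloride | O=C(Cl)c1ccc(OCc2ccccc2)c(OCc2ccccc2)c1 | intermediate
21 | lithium (Z)-2-(benzyloxy)-1-[6-ethoxy-2,4-bis(methoxymethoxy)-3-(3-methylbut-2-enyl)phenyl]ethen-1-olate | [Li]O/C(=C\OCc1ccccc1)c1c(OCC)cc(OCOC)c(CC=C(C)C)c1OCOC | intermediate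
22 | 2-(benzyloxy)-1-[3,4-bis(benzyloxy)phenyl]-3-[6-ethoxy-2,4-bis(methoxymethoxy)-3-(3-methylbut-2-enyl)phenyl]propane-1,3-dione (racemic) | CCOc1cc(OCOC)c(CC=C(C)C)c(OCOC)c1C(=O)C(OCc1ccccc1)C(=O)c1ccc(OCc2ccccc2)c(OCc2ccccc2)c1 | intermediate
23 | 2-(benzyloxy)-1-[3,4-bis(benzyloxy)phenyl]-3-[6-ethoxy-2,4-dihydroxy-3-(3-methylbut-2-enyl)phenyl]propane-1,3-dione (racemic) | CCOc1cc(O)c(CC=C(C)C)c(O)c1C(=O)C(OCc1ccccc1)C(=O)c1ccc(OCc2ccccc2)c(OCc2ccccc2)c1 | intermediate
24 | 3-(benzyloxy)-2-[3,4-bis(benzyloxy)phenyl]-5-ethoxy-2,7-dihydroxy-8-(3-methylbut-2-enyl)-2,3-dihydro-4H-chromen-4-one (racemic, mixture of diastereomers) | CCOc1cc(O)c(CC=C(C)C)c2OC(O)(c3ccc(OCc4ccccc4)c(OCc4ccccc4)c3)C(OCc3ccccc3)C(=O)c12 | intermediate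
25 | 3-(benzyloxy)-2-[3,4-bis(benzyloxy)phenyl]-5-ethoxy-7-hydroxy-8-(3-methylbut-2-enyl)-4H-chromen-4-one | CCOc1cc(O)c(CC=C(C)C)c2oc(-c3ccc(OCc4ccccc4)c(OCc4ccccc4)c3)c(OCc3ccccc3)c(=O)c12 | intermediate
26 | 8-prenylquercetin, 2-(3,4-dihydroxyphenyl)-3,5,7-trihydroxy-8-(3-methylbut-2-enyl)-4H-chromen-4-one | CC(C)=CCc1c(O)cc(O)c2c(=O)c(O)c(-c3ccc(O)c(O)c3)oc12 | target

Total step count: 10. Longest linear sequence: 9 steps (steps 1–6 and 8–10; step 7 is a one-step side branch).

Steps most likely to fail, riskiest first: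

Step 10. HCl set free at the C7 hydroxyl and during benzyl transfer may protonate the prenyl double bond before the pyridine traps it, after which the C7 oxygen or chloride adds to the tertiary cation. The ethyl ether may also cleave only at temperatures where this protonation becomes fast. The fallback sets out from 25 and comes back at 26. Compound 25 would be heated with MgI2·OEt2 in toluene, where magnesium held between the C4 carbonyl and the flanking C5 and C3 oxygens lets iodide dealkylate these two ethers without a Brønsted acid. This should give 2-[3,4-bis(benzyloxy)phenyl]-3,5,7-trihydroxy-8-(3-methylbut-2-enyl)-4H-chromen-4-one F1. The two ring B benzyl ethers of F1 would then be removed by transfer hydrogenolysis (Pd/C, cyclohexa-1,4-diene, EtOH, rt), which should spare the trisubstituted olefin, to give 26.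

Step 3. The first ring opening of 7 is slowed by the vinylogous-ester character of the 3-ethoxy enone and may need temperatures at which ketene 8 dimerises or acylates phenol 12 and the siloxyalkyne is consumed. The fallback sets out from 6 and comes back at 9, and so at 12. Ketene 8 would be made at room temperature by 1,4-dehydrochlorination in place of ring opening. Commercial ethyl (E)-3-ethoxybut-2-enoate would be saponified (NaOH, aq. EtOH) to (E)-3-ethoxybut-2-enoic acid F2, which with (COCl)2 should give (E)-3-ethoxybut-2-enoyl chloride F3. Slow addition of Et3N to F3 and 6 in toluene removes a γ-hydrogen and chloride to give 8, which 6 should trap in the same [2+2] cycloaddition to 9. Brief heating of crude 9 at 80 °C would then complete the rearrangement through 10 and 11 to 12.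

Step 8. The hindered, chelated enolate 21 may be acylated on oxygen (enol ester in place of diketone), or proton transfer from the product may stop the reaction early. The fallback sets out from 18 and comes back at 25 through 23 and 24. The C–C bond would be made by intramolecular acyl transfer (Baker–Venkataraman rearrangement). Short treatment of 18 with catalytic HCl in MeOH at 0 °C should cleave first the acetal next to the ketone, giving 2-(benzyloxy)-1-[6-ethoxy-2-hydroxy-4-(methoxymethoxy)-3-(3-methylbut-2-enyl)phenyl]ethan-1-one F4. Esterification of F4 with 20 (Et3N, DMAP, CH2Cl2) would give 2-[(benzyloxy)acetyl]-3-ethoxy-5-(methoxymethoxy)-6-(3-methylbut-2-enyl)phenyl 3,4-bis(benzyloxy)benzoate F5. Base (KOtBu, THF, 0 °C) should move the aroyl group from oxygen to the enolate carbon to give 2-(benzyloxy)-1-[3,4-bis(benzyloxy)phenyl]-3-[6-ethoxy-2-hydroxy-4-(methoxymethoxy)-3-(3-methylbut-2-enyl)phenyl]propane-1,3-dione F6. The acid treatment of step 9 would then convert F6 through 23 and 24 into 25.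

Further compounds
F1 | step 10 | 2-[3,4-bis(benzyloxy)phenyl]-3,5,7-trihydroxy-8-(3-methylbut-2-enyl)-4H-chromen-4-one | CC(C)=CCc1c(O)cc(O)c2c(=O)c(O)c(-c3ccc(OCc4ccccc4)c(OCc4ccccc4)c3)oc12
F2 | step 3 | (E)-3-ethoxybut-2-enoic acid | CCO/C(C)=C/C(=O)O
F3 | step 3 | (E)-3-ethoxybut-2-enoyl chloride | CCO/C(C)=C/C(=O)Cl
F4 | step 8 | 2-(benzyloxy)-1-[6-ethoxy-2-hydroxy-4-(methoxymethoxy)-3-(3-methylbut-2-enyl)phenyl]ethan-1-one | CCOc1cc(OCOC)c(CC=C(C)C)c(O)c1C(=O)COCc1ccccc1
F5 | step 8 | 2-[(benzyloxy)acetyl]-3-ethoxy-5-(methoxymethoxy)-6-(3-methylbut-2-enyl)phenyl 3,4-bis(benzyloxy)benzoate | CCOc1cc(OCOC)c(CC=C(C)C)c(OC(=O)c2ccc(OCc3ccccc3)c(OCc3ccccc3)c2)c1C(=O)COCc1ccccc1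
F6 | step 8 | 2-(benzyloxy)-1-[3,4-bis(benzyloxy)phenyl]-3-[6-ethoxy-2-hydroxy-4-(methoxymethoxy)-3-(3-methylbut-2-enyl)phenyl]propane-1,3-dione (racemic) | CCOc1cc(OCOC)c(CC=C(C)C)c(O)c1C(=O)C(OCc1ccccc1)C(=O)c1ccc(OCc2ccccc2)c(OCc2ccccc2)c1
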